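## Structural features

The target is a cyclobutane in which every ring carbon is a CH stereocentre. Two neighbouring carbons (called Ca and Cd below) each carry a 2-amino-1H-imidazol-4-yl ring bonded through its C4, and the other two (Cb and Cc) each carry a CH2–NH–C(=O)–pyrrol-2-yl arm. The four contiguous stereocentres are all-trans, so the substituents alternate above and below the ring, which is also the thermodynamically preferred arrangement. One pyrrole carries bromine at C4 and the other does not, and this alone breaks the C2 axis through the midpoints of the Ca–Cd and Cb–Cc bonds. The 2-aminoimidazoles are cyclic guanidines (polar, basic, oxidation-prone, awkward on silica), the bromopyrrole is electron-rich, and any ring carbon that carries a carbonyl group during the synthesis is epimerisable. The real difficulty is twofold: making the tetrasubstituted four-membered ring as one enantiomer, and carrying two guanidine heterocycles plus two different acyl groups on homotopic nitrogens through the endgame. The key step exploits the fact that in each aminoimidazole the N1–C2(NH2)–N3 unit bridges C5 (a CH) and C4 (bonded to Ca or Cd), so that the C4–C5 pair is a bromomethyl ketone in disguise and the N–C–N unit can be delivered by a neutral 2-aminoazine whose three extra carbons are excised later.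

## Logic of the disconnections

**24 to 23.** No skeletal bond of 24 is cut. In each heterocycle the ring N–H and the exocyclic NH2 are tied back together through a CH=CH–CH bridge (two N–C bonds per ring in the retro direction). The reason is to keep both guanidines masked, neutral and silica-compatible until the last operation. The gain is that every earlier intermediate is an ordinary organic-soluble compound. The demand is that the forward excision of the two bridges spares two secondary pyrrole amides and an aryl C–Br bond.

**23 to 21 and 22.** The amide N–C(=O) bond of the bromine-free arm is cut. This is a plain acylation of a primary amine and removes one heteroaryl unit. The demand is chemoselective N-acylation next to pyrrole N–H groups and weakly basic fused heterocycles.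

**21 to 18 and 19 (through 20).** The second amide N–C(=O) bond and both carbamate N–C bonds are cut. This exposes 20, whose two amines are homotopic, so all earlier chemistry is twofold on a C2-symmetric skeleton. The demand is mono-acylation of one of two equivalent amines, which is inherently statistical and therefore must be done where separation and recycling are easy.

**18 to 15 and 16.** In each fused imidazole the bond from the bridgehead nitrogen to the ring CH and the bond from N1 to the carbon attached to the cyclobutane are cut: four C–N bonds and two rings. Two heterocycles collapse to two bromoacetyl groups on a C2-symmetric carbocycle. The demands are alkylation at the ring nitrogen instead of the amino group, complete twofold reaction, and conditions mild enough that Ca and Cd stay trans until aromatisation fixes them.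

**15 to 12 (through 13 and 14).** Both C(=O)–CH2Br bonds are cut, a one-carbon homologation of a carboxylic acid. The gain is that 12 is a simple trans diacid. The demand is homologation without loss of the acid-labile carbamates.

**12 to 10, 8, 7 and 6.** No C–C bond is cut. The acid carbons on Ca and Cd go back to benzyl-protected CH2O groups, and the CH2–N bonds on Cb and Cc go back to C–O and then to ester carbonyls. The reason is that the Ca/Cd arms must be inert while the Cb/Cc arms serve as enolisable esters for ring closure. The demand is that each reagent distinguishes the two pairs of arms.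

**6 to 4 (through 5).** The ring bond Cb–Cc between the two ester α-carbons is cut. Both carbons are enolate carbons, so the bond can be made by oxidative coupling. The gain is that 4 is acyclic and has only two stereocentres. The demand is that 4-exo-tet closure beats Claisen-type cyclisation and intermolecular coupling, and that the two new stereocentres end up trans to their neighbours.

**4 to 3, 2 and 1.** The two ester carbons of 4 are reconnected as a ring C=C (ozonolysis transform), and the benzyl ethers are traced back through 2 to 1. The gain is a purchasable enantiopure six-membered ring whose trans stereocentres become Ca and Cd. The demand is that ozone cleaves the alkene faster than it oxidises the benzyl ethers.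

## Other disconnections considered

**Alternative 1:** The cut is the same ring bond that step 4 makes, but made pericyclically from an aromatic precursor. Phthalic acid A1 would be reduced and dehydrated to cis-1,2-dihydrophthalic anhydride A2. On irradiation the diene of A2 should close by a disrotatory 4π electrocyclisation to the cis-fused bicyclic anhydride A3. Ozonolysis of the cyclobutene of A3 would then expose two carbonyl arms beside the anhydride.
- In favour: all four ring carbons and all four substituent carbons come from A1 in about three operations. The ring-forming step needs no reagent and is stereospecific. The two pairs of arms are already differentiated, one pair at the carboxyl level (suited to bromoketone homologation) and one at the aldehyde level (suited to reductive amination).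
- Against: A3 is meso and its arms emerge cis,trans,cis, so two epimerisations are needed; these are downhill and plausible. The absolute configuration must be imposed by desymmetrising the anhydride or by resolution, and which enantiotopic half epimerises then decides the enantiomer. Dilute photochemistry and ozonolysis of a strained cyclobutene are further burdens.
- Comparison: structurally it solves only the carbocycle and would still feed into the heteroannulation of step 10. Mechanistically it trades an ionic closure with chirality carried from 1 for an achiral pericyclic one. It is better than the chosen plan in step count to a fully substituted four-membered ring and in avoiding cryogenic dienolate chemistry. It is equal or worse once enantiocontrol and the epimerisations are counted.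

**Alternative 2:** The cut removes one ring carbon: both ring bonds to the ester-bearing carbon are disconnected. The sulfonylcyclopropanol A4 would release the trans-disubstituted cyclopropanone A5 under mild base. Ethyl diazoacetate A6 would add through its diazo carbon to the carbonyl of A5, and a 1,2-shift with loss of N2 would expand the ring to the cyclobutanone A7.
- In favour: the two benzyloxymethyl stereocentres come from the chiral pool and the shift is stereoretentive. The two migrating carbons of A5 are homotopic, so there is no regiochemical issue. Ring formation is intramolecular and cannot oligomerise. The epimerisable β-keto ester A7 should settle trans.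
- Against: A7 carries only three of the four substituent carbons. The ketone carbon must still be homologated and its configuration set, which adds steps and a new stereochemical event. A4 itself needs several steps, and a second insertion of A6 or epoxide formation can compete.
- Comparison: it is equal to the chosen plan in absolute stereocontrol, since both draw on the chiral pool. It is better in one respect: the ketone and ester carbons of A7 are chemically different, so the two unlike pyrrole amides could in principle be introduced without the statistical step 11. It is worse in step economy, because the chosen plan has every substituent carbon in place before the ring closes.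

**Alternative 3:** The cut is the two C(ring)–C(heteroaryl) bonds. The trans diamide A8, a (1R,2R)-configured cyclobutane carrying two quinolin-8-yl carboxamides, would be arylated twice with 4-iodo-1-trityl-1H-imidazole A9 under Pd(OAc)2 catalysis with a silver carboxylate. The reaction would run through amide-directed palladacycles of divalent palladium and oxidative addition to tetravalent palladium, and should give the bis(imidazolyl) diamide A10 with each imidazole cis to its neighbouring amide.
- In favour: intact heterocycles are attached directly to a simple resolved cyclobutane. Stereocontrol at Ca and Cd is substrate-directed. No α-haloketone, diazo or azide chemistry is needed.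
- Against: the imidazoles of A10 lack the 2-amino groups, so two late C2 aminations are required. The basic azole nitrogen and the bulky trityl group of A9 make it a poor partner for this catalysis, and the second arylation is at a more hindered methylene. Both amide carbons must then be epimerised to reach all-trans. The robust aminoquinoline amides must be cleaved and converted to CH2NH2, since direct reduction would leave N-quinolyl amines.
- Comparison: structurally it attacks the same two bonds as the chosen plan reaches through ketones. It is equal or better in convergence and in step count up to the arylated core. It is worse afterwards, where the chosen plan needs only deprotection, two acylations and unmasking. The heteroannulation of step 10 is also metal-free and indifferent to regiochemistry, which the arylation is not.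

Key step: step 10

Remark: (1S,2S)-1 is taken to be purchasable enantiopure. Mapped atom by atom, C1 and C2 of 1 become Ca and Cd of 24 with all bonds at each centre retained, so this is the correct enantiomer. Descriptors of later intermediates change only because substituent priorities change.

Remark: half-converted species of the twofold reactions on the C2-symmetric intermediates are assumed not to accumulate and are not listed separately. 24 is drawn as the free base and would be isolated by reverse-phase chromatography.

Step 1
Reactants: 1 (1S,2S)-cyclohex-4-ene-1,2-dicarboxylic acid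
Product: 2 [(1S,2S)-cyclohex-4-ene-1,2-diyl]dimethanol
Conditions: LiAlH4, THF, 0 °C to reflux; aqueous NaOH work-up
Reagents that add atoms: none
Why: Hydride reduction of a carboxylic acid to the primary alcohol; the carboxylate salts do not enolise, so both stereocentres are retained and the alkene is untouched.

Step 2
Reactants: 2 [(1S,2S)-cyclohex-4-ene-1,2-diyl]dimethanol
Product: 3 (4S,5S)-4,5-bis[(benzyloxy)methyl]cyclohex-1-ene
Conditions: NaH, BnBr, Bu4NI (cat.), THF/DMF, 0 °C to rt
Reagents that add atoms: benzyl bromide BrCc1ccccc1
Why: Williamson etherification of two unhindered primary alkoxides; the ethers are inert to ozone at low temperature, to amide bases and to hydride, which the next three steps require.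

Step 3
Reactants: 3 (4S,5S)-4,5-bis[(benzyloxy)methyl]cyclohex-1-ene
Product: 4 dimethyl (3S,4S)-3,4-bis[(benzyloxy)methyl]hexanedioate
Conditions: O3 (to alkene end-point), 2.5 M NaOH in MeOH, CH2Cl2, −78 °C; then H2O, rt
Reagents that add atoms: ozone [O-][O+]=O; methanol CO
Why: Ozonolysis with in situ oxidative esterification: the carbonyl oxide is trapped by methanol and dehydrated by base, and the aldehyde terminus is oxidised as its hemiacetal, so both alkene carbons should emerge as methyl esters; the stereocentres are β to the new carbonyls and cannot epimerise.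

Step 4
Reactants: 4 dimethyl (3S,4S)-3,4-bis[(benzyloxy)methyl]hexanedioate
Product: 6 dimethyl (1S,2S,3R,4R)-3,4-bis[(benzyloxy)methyl]cyclobutane-1,2-dicarboxylate (all-trans), via α-iodo diester 5 (not isolated)
Conditions: 4 added to LiN(i-Pr)2 (2.2 equiv), THF, −78 °C; I2 (1.0 equiv), −78 °C to rt; then NaOMe (0.2 equiv), MeOH, rt
Reagents that add atoms: none
Why: Intramolecular oxidative coupling of a diester bis-enolate: one enolate is iodinated and the other displaces iodide in a 4-exo-tet SN2 closure, while inverse addition keeps free ester and enolate apart and so suppresses Dieckmann condensation. The two new stereocentres Cb and Cc are ester α-carbons flanked by the fixed centres Ca and Cd, so NaOMe equilibration should converge any cis isomer on the all-trans diester.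

Step 5
Reactants: 6 dimethyl (1S,2S,3R,4R)-3,4-bis[(benzyloxy)methyl]cyclobutane-1,2-dicarboxylate
Product: 7 {(1R,2R,3S,4S)-3,4-bis[(benzyloxy)methyl]cyclobutane-1,2-diyl}dimethanol
Conditions: LiAlH4, THF, 0 °C to rt
Reagents that add atoms: none
Why: Ester reduction to primary alcohols; benzyl ethers are inert, and Cb and Cc cease to be epimerisable, which locks the all-trans ring.

Step 6
Reactants: 7 {(1R,2R,3S,4S)-3,4-bis[(benzyloxy)methyl]cyclobutane-1,2-diyl}dimethanol
Product: 8 (1R,2R,3S,4S)-1,2-bis(azidomethyl)-3,4-bis[(benzyloxy)methyl]cyclobutane
Conditions: (PhO)2P(O)N3, PPh3, DIAD, THF, 0 °C to rt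
Reagents that add atoms: diphenyl phosphoryl azide [N-]=[N+]=NP(=O)(Oc1ccccc1)Oc1ccccc1
Why: Mitsunobu azidation at two primary carbons, with no ring stereocentre involved; cyclodehydration to a tetrahydrofuran is disfavoured because it would need a trans-fused bicyclo[3.2.0] ring, and the product has a (C + O)/N ratio of 4, which keeps it in the safely handled range.

Step 7
Reactants: 8 (1R,2R,3S,4S)-1,2-bis(azidomethyl)-3,4-bis[(benzyloxy)methyl]cyclobutane
Product: 10 di-tert-butyl {[(1R,2R,3S,4S)-3,4-bis(hydroxymethyl)cyclobutane-1,2-diyl]bis(methylene)}dicarbamate, via bis(carbamate) dibenzyl ether 9 (not isolated)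
Conditions: H2 (3 atm), Pd(OH)2/C, Boc2O (2.4 equiv), EtOAc/MeOH, rt
Reagents that add atoms: di-tert-butyl dicarbonate CC(C)(C)OC(=O)OC(=O)OC(C)(C)C
Why: Catalytic hydrogenation reduces the azides to amines, which Boc2O traps at once as carbamates so that they cannot poison the catalyst; hydrogenolysis of the two benzyl ethers then follows on the same catalyst.

Step 8
Reactants: 10 di-tert-butyl {[(1R,2R,3S,4S)-3,4-bis(hydroxymethyl)cyclobutane-1,2-diyl]bis(methylene)}dicarbamate
Product: 12 (1S,2S,3R,4R)-3,4-bis{[(tert-butoxycarbonyl)amino]methyl}cyclobutane-1,2-dicarboxylic acid, via dialdehyde 11 (not isolated)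
Conditions: TEMPO (0.2 equiv), PhI(OAc)2 (4.4 equiv), MeCN/H2O 1:1, rt
Reagents that add atoms: water O
Why: Oxoammonium-mediated oxidation of primary alcohols through the aldehyde hydrates to the acids; lactol and lactone formation between the two arms is blocked because it would need a trans-fused five-membered ring, and Ca and Cd, now α to carbonyl groups, already sit in the thermodynamically preferred trans arrangement.

Step 9
Reactants: 12 (1S,2S,3R,4R)-3,4-bis{[(tert-butoxycarbonyl)amino]methyl}cyclobutane-1,2-dicarboxylic acid
Product: 15 di-tert-butyl {[(1R,2R,3S,4S)-3,4-bis(2-bromoacetyl)cyclobutane-1,2-diyl]bis(methylene)}dicarbamate, via bis(isobutyl carbonate) mixed anhydride 13 (not isolated), via bis(diazomethyl ketone) 14 (not isolated)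
Conditions: i-BuOCOCl, N-methylmorpholine, THF, −15 °C; TMSCHN2 (2 M in hexanes), MeCN, 0 °C to rt, aqueous wash; crude 14, 48% aq. HBr (2.2 equiv), THF, 0 °C
Reagents that add atoms: (trimethylsilyl)diazomethane C[Si](C)(C)C=[N+]=[N-]; hydrogen bromide Br
Why: Arndt–Eistert-type acylation of the non-explosive silyl diazomethane by the mixed anhydride, then hydrobromination of the diazoketone with loss of N2 (Nierenstein-type); the trans diacid cannot close to a cyclic anhydride, and a near-stoichiometric amount of cold HBr is consumed by the diazo groups before it can cleave the carbamates.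

Step 10
Reactants: 15 di-tert-butyl {[(1R,2R,3S,4S)-3,4-bis(2-bromoacetyl)cyclobutane-1,2-diyl]bis(methylene)}dicarbamate; 16 2-aminopyrimidine
Product: 18 di-tert-butyl {[(1R,2R,3S,4S)-3,4-bis(imidazo[1,2-a]pyrimidin-2-yl)cyclobutane-1,2-diyl]bis(methylene)}dicarbamate, via bis(pyrimidinium) dibromide 17 (not isolated)
Conditions: 16 (5 equiv), NaHCO3 (4 equiv), EtOH, 25 °C (12 h), then 75 °C
Reagents that add atoms: none
Why: A ring nitrogen of 16 displaces bromide at each CH2Br (SN2) to give 17, after which the amino group adds to the neighbouring ketone and the carbinolamine loses water. The closest known reaction type is the Tschitschibabin-type condensation of 2-aminoazines with α-haloketones to imidazo-fused azines. Each of the two imidazole rings closes by a 5-exo-trig attack of nitrogen on C=O, and dehydration aromatises it. No stereocentre is created: Ca and Cd enter as ketone α-carbons in the thermodynamically preferred trans arrangement and are fixed once their substituents are aromatic. The step needs alkylation at the ring nitrogen and not at NH2, which amidine resonance secures, and because 16 is symmetrical only one fused isomer can form. It also needs intermolecular alkylation by 16 to outrun attack of the first-formed heterocycle or of a carbamate N–H on the remaining bromoacetyl group; the excess of 16, the poor nucleophilicity of a carbamate N–H under bicarbonate, the trans ring fusion that either closure would demand and alkylation of both arms at 25 °C before heating should secure this. NaHCO3 takes up the HBr that would otherwise cleave the carbamates and is too weak to promote enolisation of the ketones.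

Step 11
Reactants: 18 di-tert-butyl {[(1R,2R,3S,4S)-3,4-bis(imidazo[1,2-a]pyrimidin-2-yl)cyclobutane-1,2-diyl]bis(methylene)}dicarbamate; 19 1-(4-bromo-1H-pyrrol-2-yl)-2,2,2-trichloroethanone
Product: 21 N-{[(1R,2R,3S,4S)-2-(aminomethyl)-3,4-bis(imidazo[1,2-a]pyrimidin-2-yl)cyclobutyl]methyl}-4-bromo-1H-pyrrole-2-carboxamide, via diamine 20 (not isolated)
Conditions: CF3CO2H/CH2Cl2 1:3, 0 °C to rt, evaporate; then 19 (0.9 equiv, slow addition), i-Pr2NEt, DMF, 0 °C to rt
Reagents that add atoms: none
Why: Acidolysis of the carbamates (the fused heterocycles are merely protonated) and then haloform-type acylation of a primary amine by the trichloromethyl ketone; the two amines of 20 are homotopic, so mono-acylation gives a single compound, and slow addition of a deficit of 19 limits double acylation. Unreacted 20 and the bis-amide differ from 21 by one primary amine each, so they should separate on silica with an ammoniacal eluent, and recovered 20 can be recycled.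

Step 12
Reactants: 21 N-{[(1R,2R,3S,4S)-2-(aminomethyl)-3,4-bis(imidazo[1,2-a]pyrimidin-2-yl)cyclobutyl]methyl}-4-bromo-1H-pyrrole-2-carboxamide; 22 2,2,2-trichloro-1-(1H-pyrrol-2-yl)ethanone
Product: 23 4-bromo-N-({(1R,2R,3S,4S)-3,4-bis(imidazo[1,2-a]pyrimidin-2-yl)-2-[(1H-pyrrole-2-carboxamido)methyl]cyclobutyl}methyl)-1H-pyrrole-2-carboxamide
Conditions: 22 (1.3 equiv), i-Pr2NEt, DMF, rt
Reagents that add atoms: none
Why: The same haloform-type amine acylation on the remaining primary amine; pyrrole N–H groups and the fused heterocycles are not acylated by this mild donor.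

Step 13
Reactants: 23 4-bromo-N-({(1R,2R,3S,4S)-3,4-bis(imidazo[1,2-a]pyrimidin-2-yl)-2-[(1H-pyrrole-2-carboxamido)methyl]cyclobutyl}methyl)-1H-pyrrole-2-carboxamide
Product: 24 4-bromo-N-({(1R,2R,3S,4S)-3,4-bis(2-amino-1H-imidazol-4-yl)-2-[(1H-pyrrole-2-carboxamido)methyl]cyclobutyl}methyl)-1H-pyrrole-2-carboxamide (desbromosceptrine)
Conditions: N2H4·H2O (20 equiv), EtOH, reflux, N2 atmosphere; reverse-phase chromatography
Reagents that add atoms: none
Why: Hydrazinolysis of imidazo[1,2-a]pyrimidines: hydrazine adds to the electron-poor pyrimidine ring, the ring opens and the three-carbon bridge leaves as pyrazole, turning the bridgehead nitrogen into the imidazole N–H and the other into the exocyclic NH2; secondary pyrrole amides and the pyrrole C–Br bond should not react with hydrazine at this temperature, and no stereocentre is touched.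

Compound list

1 | (1S,2S)-cyclohex-4-ene-1,2-dicarboxylic acid | OC(=O)[C@H]1CC=CC[C@@H]1C(=O)O | starting material
2 | [(1S,2S)-cyclohex-4-ene-1,2-diyl]dimethanol | OC[C@H]1CC=CC[C@@H]1CO | intermediate
3 | (4S,5S)-4,5-bis[(benzyloxy)methyl]cyclohex-1-ene | C(OCc1ccccc1)[C@H]1CC=CC[C@@H]1COCc1ccccc1 | intermediate
4 | dimethyl (3S,4S)-3,4-bis[(benzyloxy)methyl]hexanedioate | COC(=O)C[C@H](COCc1ccccc1)[C@@H](COCc1ccccc1)CC(=O)OC | intermediate
5 | dimethyl 3,4-bis[(benzyloxy)methyl]-2-iodohexanedioate (present as its lithium enolate; C3 and C4 as in 4, C2 unassigned) | COC(=O)C(I)[C@H](COCc1ccccc1)[C@@H](COCc1ccccc1)CC(=O)OC | intermediate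
6 | dimethyl (1S,2S,3R,4R)-3,4-bis[(benzyloxy)methyl]cyclobutane-1,2-dicarboxylate (all-trans) | c1ccccc1COC[C@H]2[C@H](C(=O)OC)[C@@H](C(=O)OC)[C@@H]2COCc1ccccc1 | intermediate
7 | {(1R,2R,3S,4S)-3,4-bis[(benzyloxy)methyl]cyclobutane-1,2-diyl}dimethanol (all-trans) | c1ccccc1COC[C@H]2[C@H](CO)[C@@H](CO)[C@@H]2COCc1ccccc1 | intermediate
8 | (1R,2R,3S,4S)-1,2-bis(azidomethyl)-3,4-bis[(benzyloxy)methyl]cyclobutane (all-trans) | c1ccccc1COC[C@H]2[C@H](CN=[N+]=[N-])[C@@H](CN=[N+]=[N-])[C@@H]2COCc1ccccc1 | intermediate
9 | di-tert-butyl {[(1R,2R,3S,4S)-3,4-bis[(benzyloxy)methyl]cyclobutane-1,2-diyl]bis(methylene)}dicarbamate | c1ccccc1COC[C@H]2[C@H](CNC(=O)OC(C)(C)C)[C@@H](CNC(=O)OC(C)(C)C)[C@@H]2COCc1ccccc1 | intermediate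
10 | di-tert-butyl {[(1R,2R,3S,4S)-3,4-bis(hydroxymethyl)cyclobutane-1,2-diyl]bis(methylene)}dicarbamate | OC[C@H]1[C@H](CNC(=O)OC(C)(C)C)[C@@H](CNC(=O)OC(C)(C)C)[C@@H]1CO | intermediate
11 | di-tert-butyl {[(1R,2R,3S,4S)-3,4-diformylcyclobutane-1,2-diyl]bis(methylene)}dicarbamate | O=C[C@H]1[C@H](CNC(=O)OC(C)(C)C)[C@@H](CNC(=O)OC(C)(C)C)[C@@H]1C=O | intermediate
12 | (1S,2S,3R,4R)-3,4-bis{[(tert-butoxycarbonyl)amino]methyl}cyclobutane-1,2-dicarboxylic acid | OC(=O)[C@H]1[C@H](CNC(=O)OC(C)(C)C)[C@@H](CNC(=O)OC(C)(C)C)[C@@H]1C(=O)O | intermediate
13 | (1S,2S,3R,4R)-3,4-bis{[(tert-butoxycarbonyl)amino]methyl}cyclobutane-1,2-dicarboxylic bis(isobutyl carbonic) anhydride (all-trans) | CC(C)COC(=O)OC(=O)[C@H]1[C@H](CNC(=O)OC(C)(C)C)[C@@H](CNC(=O)OC(C)(C)C)[C@@H]1C(=O)OC(=O)OCC(C)C | intermediate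
14 | di-tert-butyl {[(1R,2R,3S,4S)-3,4-bis(2-diazoacetyl)cyclobutane-1,2-diyl]bis(methylene)}dicarbamate | [N-]=[N+]=CC(=O)[C@H]1[C@H](CNC(=O)OC(C)(C)C)[C@@H](CNC(=O)OC(C)(C)C)[C@@H]1C(=O)C=[N+]=[N-] | intermediate
15 | di-tert-butyl {[(1R,2R,3S,4S)-3,4-bis(2-bromoacetyl)cyclobutane-1,2-diyl]bis(methylene)}dicarbamate (all-trans) | BrCC(=O)[C@H]1[C@H](CNC(=O)OC(C)(C)C)[C@@H](CNC(=O)OC(C)(C)C)[C@@H]1C(=O)CBr | intermediate
16 | 2-aminopyrimidine | Nc1ncccn1 | starting material
17 | 1,1'-{[(1S,2S,3R,4R)-3,4-bis{[(tert-butoxycarbonyl)amino]methyl}cyclobutane-1,2-diyl]bis(2-oxoethane-2,1-diyl)}bis(2-aminopyrimidin-1-ium) dibromide | [Br-].[Br-].Nc1nccc[n+]1CC(=O)[C@H]1[C@H](CNC(=O)OC(C)(C)C)[C@@H](CNC(=O)OC(C)(C)C)[C@@H]1C(=O)C[n+]1cccnc1N | intermediate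
18 | di-tert-butyl {[(1R,2R,3S,4S)-3,4-bis(imidazo[1,2-a]pyrimidin-2-yl)cyclobutane-1,2-diyl]bis(methylene)}dicarbamate (all-trans) | n1c2ncccn2cc1[C@H]3[C@H](CNC(=O)OC(C)(C)C)[C@@H](CNC(=O)OC(C)(C)C)[C@@H]3c1cn2cccnc2n1 | intermediate
19 | 1-(4-bromo-1H-pyrrol-2-yl)-2,2,2-trichloroethanone | O=C(c1cc(Br)c[nH]1)C(Cl)(Cl)Cl | starting material
20 | [(1R,2R,3S,4S)-3,4-bis(imidazo[1,2-a]pyrimidin-2-yl)cyclobutane-1,2-diyl]dimethanamine | n1c2ncccn2cc1[C@H]3[C@H](CN)[C@@H](CN)[C@@H]3c1cn2cccnc2n1 | intermediate
21 | N-{[(1R,2R,3S,4S)-2-(aminomethyl)-3,4-bis(imidazo[1,2-a]pyrimidin-2-yl)cyclobutyl]methyl}-4-bromo-1H-pyrrole-2-carboxamide | n1c2ncccn2cc1[C@H]3[C@H](CN)[C@@H](CNC(=O)c4cc(Br)c[nH]4)[C@@H]3c1cn2cccnc2n1 | intermediate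
22 | 2,2,2-trichloro-1-(1H-pyrrol-2-yl)ethanone | O=C(c1ccc[nH]1)C(Cl)(Cl)Cl | starting material
23 | 4-bromo-N-({(1R,2R,3S,4S)-3,4-bis(imidazo[1,2-a]pyrimidin-2-yl)-2-[(1H-pyrrole-2-carboxamido)methyl]cyclobutyl}methyl)-1H-pyrrole-2-carboxamide | n1c2ncccn2cc1[C@H]3[C@H](CNC(=O)c4ccc[nH]4)[C@@H](CNC(=O)c4cc(Br)c[nH]4)[C@@H]3c1cn2cccnc2n1 | intermediate
24 | desbromosceptrine, 4-bromo-N-({(1R,2R,3S,4S)-3,4-bis(2-amino-1H-imidazol-4-yl)-2-[(1H-pyrrole-2-carboxamido)methyl]cyclobutyl}methyl)-1H-pyrrole-2-carboxamide (all-trans) | Nc1ncc([C@H]2[C@H](CNC(=O)c3ccc[nH]3)[C@@H](CNC(=O)c3cc(Br)c[nH]3)[C@@H]2c2cnc(N)[nH]2)[nH]1 | target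

Total step count: 13. Longest linear sequence: 13 steps (1 to 24); 16, 19 and 22 are purchased.

Least certain steps

**Step 10 (key step).** The second annulation may lag behind the first. The nucleophilic N1 of the first-formed fused ring, or a carbamate nitrogen, could then attack the remaining bromoacetyl group intramolecularly, and HBr build-up with enolisation of the bromoketone could add carbamate loss and epimerisation. Fallback, setting out from 15 and returning at 24: drop the pyrimidine mask and condense 15 with N-Boc-guanidine in DMF at rt, which should give the tetra-Boc bis(2-aminoimidazole) F1. CF3CO2H would then remove all four Boc groups to give the tetraamine F2. Mono-acylation with 19 would give the bromopyrrole mono-amide F3, and acylation of F3 with 22 would give 24. The price is a statistical acylation on a polar, unmasked intermediate.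

**Step 4.** Dieckmann-type acylation, intermolecular coupling, double iodination or dehydroiodination of the iodo ester may compete with the strained 4-exo-tet closure, because the closure must win a race set up in one pot at low temperature. Fallback, setting out from 4 and returning at 6: separate halogenation from ring closure. Mono-deprotonation of 4 with LiN(SiMe3)2 (1 equiv) and bromination with N-bromosuccinimide would give the α-bromo diester F4, which is purified. KOt-Bu in t-BuOH/THF at high dilution would then close the ring by reversible enolisation and irreversible intramolecular alkylation, and NaOMe equilibration would deliver 6.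

**Step 9.** Attack of the silyl diazomethane at the carbonate carbonyl of the hindered mixed anhydride would return ester instead of diazoketone. Acid-promoted carbamate cleavage during hydrobromination is the second risk. Fallback, setting out from 12 and returning at 15, diazo-free: activate 12 with 1,1'-carbonyldiimidazole to the bis(acyl imidazole) F5. Treat F5 with dimethylsulfoxonium methylide (from Me3S(O)I and KOt-Bu) to give the bis(β-keto sulfoxonium ylide) F6. Protonation of F6 with MeSO3H in the presence of LiBr in THF lets bromide displace dimethyl sulfoxide and should give 15.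

**Step 13.** Ring cleavage of the neutral, non-quaternised heterocycles may be slow, and forcing conditions could bring on hydrazinolysis of the pyrrole amides or loss of bromine. Fallback, setting out from 18 and returning at 24: unmask before the amides exist. Hydrazine on 18 should give the bis(carbamate) bis(2-aminoimidazole) F7. CF3CO2H would then give the tetraamine F2, and acylation with 19 to the mono-amide F3 and then with 22 would give 24, as in the fallback for step 10.

**Step 7.** Amines formed before they are trapped may inhibit the catalyst, so that hydrogenolysis of the benzyl ethers stalls at 9. Fallback, setting out from 8 and returning at 10: use two mechanistically different operations. Staudinger reduction (PMe3, THF/H2O) with Boc2O gives 9, which is isolated. Dissolving-metal debenzylation (Na, liquid NH3, THF, −78 °C) then gives 10, and the carbamates should survive this. No new compound is involved.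

## Further compounds

F1 | step 10 | di-tert-butyl 4,4'-[(1S,2S,3R,4R)-3,4-bis{[(tert-butoxycarbonyl)amino]methyl}cyclobutane-1,2-diyl]bis(2-amino-1H-imidazole-1-carboxylate) | CC(C)(C)OC(=O)n1cc(nc1N)[C@H]2[C@H](CNC(=O)OC(C)(C)C)[C@@H](CNC(=O)OC(C)(C)C)[C@@H]2c1cn(C(=O)OC(C)(C)C)c(N)n1
F2 | step 10 | 4,4'-[(1S,2S,3R,4R)-3,4-bis(aminomethyl)cyclobutane-1,2-diyl]bis(1H-imidazol-2-amine) | Nc1ncc([C@H]2[C@H](CN)[C@@H](CN)[C@@H]2c2cnc(N)[nH]2)[nH]1
F3 | step 10 | N-{[(1R,2R,3S,4S)-2-(aminomethyl)-3,4-bis(2-amino-1H-imidazol-4-yl)cyclobutyl]methyl}-4-bromo-1H-pyrrole-2-carboxamide | Nc1ncc([C@H]2[C@H](CN)[C@@H](CNC(=O)c3cc(Br)c[nH]3)[C@@H]2c2cnc(N)[nH]2)[nH]1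
F4 | step 4 | dimethyl 3,4-bis[(benzyloxy)methyl]-2-bromohexanedioate (C3 and C4 as in 4, C2 either configuration) | COC(=O)C(Br)[C@H](COCc1ccccc1)[C@@H](COCc1ccccc1)CC(=O)OC
F5 | step 9 | di-tert-butyl {[(1R,2R,3S,4S)-3,4-bis(1H-imidazole-1-carbonyl)cyclobutane-1,2-diyl]bis(methylene)}dicarbamate | O=C(n1ccnc1)[C@H]1[C@H](CNC(=O)OC(C)(C)C)[C@@H](CNC(=O)OC(C)(C)C)[C@@H]1C(=O)n1ccnc1
F6 | step 9 | di-tert-butyl {[(1R,2R,3S,4S)-3,4-bis[2-(dimethyloxido-λ6-sulfanylidene)acetyl]cyclobutane-1,2-diyl]bis(methylene)}dicarbamate | CS(C)(=O)=CC(=O)[C@H]1[C@H](CNC(=O)OC(C)(C)C)[C@@H](CNC(=O)OC(C)(C)C)[C@@H]1C(=O)C=S(C)(C)=O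
F7 | step 13 | di-tert-butyl {[(1R,2R,3S,4S)-3,4-bis(2-amino-1H-imidazol-4-yl)cyclobutane-1,2-diyl]bis(methylene)}dicarbamate | Nc1ncc([C@H]2[C@H](CNC(=O)OC(C)(C)C)[C@@H](CNC(=O)OC(C)(C)C)[C@@H]2c2cnc(N)[nH]2)[nH]1
F0 | step 7 | none | none
A1 | alternative 1 | phthalic acid | OC(=O)c1ccccc1C(=O)O
A2 | alternative 1 | cis-1,2-dihydrophthalic anhydride | O=C1OC(=O)[C@@H]2C=CC=C[C@H]12
A3 | alternative 1 | bicyclo[2.2.0]hex-5-ene-2,3-dicarboxylic anhydride (meso, cyclobutene anti to the anhydride) | O=C1[C@H]2[C@H](C=C3)[C@H]3[C@H]2C(=O)O1
A4 | alternative 2 | (2S,3S)-2,3-bis[(benzyloxy)methyl]-1-(phenylsulfonyl)cyclopropan-1-ol (trans) | OC1(S(=O)(=O)c2ccccc2)[C@H](COCc2ccccc2)[C@H]1COCc1ccccc1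
A5 | alternative 2 | (2S,3S)-2,3-bis[(benzyloxy)methyl]cyclopropan-1-one (trans) | O=C1[C@H](COCc2ccccc2)[C@H]1COCc1ccccc1
A6 | alternative 2 | ethyl diazoacetate | CCOC(=O)C=[N+]=[N-]
A7 | alternative 2 | ethyl 2,3-bis[(benzyloxy)methyl]-4-oxocyclobutane-1-carboxylate (all-trans) | c1ccccc1COC[C@H]2[C@H](C(=O)OCC)C(=O)[C@@H]2COCc1ccccc1
A8 | alternative 3 | (1R,2R)-N1,N2-di(quinolin-8-yl)cyclobutane-1,2-dicarboxamide | O=C(Nc1cccc2cccnc12)[C@@H]1CC[C@H]1C(=O)Nc1cccc2cccnc12
A9 | alternative 3 | 4-iodo-1-trityl-1H-imidazole | Ic1cn(C(c2ccccc2)(c2ccccc2)c2ccccc2)cn1
A10 | alternative 3 | N1,N2-di(quinolin-8-yl)-3,4-bis(1-trityl-1H-imidazol-4-yl)cyclobutane-1,2-dicarboxamide (each imidazole cis to its neighbouring amide) | n1cn(C(c2ccccc2)(c2ccccc2)c2ccccc2)cc1[C@H]4[C@@H](C(=O)Nc2cccc3cccnc23)[C@H](C(=O)Nc2cccc3cccnc23)[C@@H]4c1cn(C(c2ccccc2)(c2ccccc2)c2ccccc2)cn1
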